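Ring B (labdane numbering) is cut at C7–C8 and C9–C10, giving a ring A 2-silyloxy diene (C7=C6–C5=C10) and an oxolan-3-one whose exocyclic (Z)-ethylidene bond C8=C9 acts as dienophile. One (4+2) annulation then closes ring B, turns C9 into the spiro centre with its ether oxygen already attached and sets the contiguous stereocentres C8, C9 and C10 against the preformed C13 centre. The feature exploited is that spiro carbon C9 lies between C8 and C10 inside ring B and next to a removable C11 carbonyl. The dienophile is a 5,5-disubstituted 2-ethylidene oxolan-3-one bearing a silyl-capped ethynyl group and a bulky silyloxymethyl arm on C13, the future dihydrofuran.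

Key step: step 10

Remark on numbering: ring A = C1–C5 and C10 (gem-dimethyl on C4); ring B = C5–C10; oxolane = O, C9, C11, C12, C13; dihydrofuran = C13, C14=C15, O, C16; methyl carbons C17 (on C8), C18/C19 (on C4), C20 (on C10); α is the face opposite to the C10 methyl group.
Assumption: for the 4,4,10-trimethyldecal-6-one stage the trans ring fusion (5α-H) is taken to be the thermodynamically preferred one, as is usual for 6-oxo labdanes.

Step 1
Reactants: 1 2-bromoprop-2-en-1-ol; 2 ethynyltrimethylsilane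
Product: 3 2-methylidene-4-(trimethylsilyl)but-3-yn-1-ol
Conditions: Pd(PPh3)2Cl2 (2 mol%), CuI (4 mol%), i-Pr2NH, THF, rt
Reagents that add atoms: none
Why: Sonogashira coupling of the vinyl bromide with the terminal alkyne runs under mild amine conditions that tolerate the free allylic alcohol and should give the 2-alkynyl allylic alcohol needed for the epoxidation.

Step 2
Reactants: 3 2-methylidene-4-(trimethylsilyl)but-3-yn-1-ol
Product: 4 [(2R)-2-[(trimethylsilyl)ethynyl]oxiran-2-yl]methanol
Conditions: Ti(OiPr)4 (10 mol%), D-(−)-diisopropyl tartrate (12 mol%), t-BuOOH, 4 Å MS, CH2Cl2, −20 °C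
Reagents that add atoms: tert-butyl hydroperoxide, CC(C)(C)OO
Why: Sharpless asymmetric epoxidation of the 2-substituted allylic alcohol sets C13 by delivery of oxygen from the titanium tartrate to one enantiotopic alkene face, and the D-(−) tartrate is expected to give the 2R epoxide (the L-(+) ester gives the S series, as in (S)-glycidol from allyl alcohol).

Step 3
Reactants: 4 [(2R)-2-[(trimethylsilyl)ethynyl]oxiran-2-yl]methanol
Product: 5 tert-butyl{[(2S)-2-[(trimethylsilyl)ethynyl]oxiran-2-yl]methoxy}diphenylsilane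
Conditions: TBDPSCl, imidazole, CH2Cl2, 0 °C → rt
Reagents that add atoms: tert-butyl(chloro)diphenylsilane, CC(C)(C)[Si](Cl)(c1ccccc1)c1ccccc1
Why: Silylation of the primary alcohol with silyl chloride and imidazole leaves the epoxide intact; the bulky, acid-stable tert-butyldiphenylsilyl group is chosen because it later shields one face of the dienophile and survives the acidic steps (the descriptor becomes S only through the priority rules).

Step 4
Reactants: 5 tert-butyl{[(2S)-2-[(trimethylsilyl)ethynyl]oxiran-2-yl]methoxy}diphenylsilane; 6 acetylene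
Product: 7 (3R)-3-{[tert-butyl(diphenyl)silyl]oxymethyl}-1-(trimethylsilyl)hexa-1,5-diyn-3-ol
Conditions: HC≡CH, n-BuLi, THF, −78 °C; BF3·OEt2; then 5, −78 °C
Reagents that add atoms: none
Why: BF3-assisted epoxide opening by lithium acetylide (Yamaguchi–Hirao alkynylation) should occur at the unsubstituted carbon C12, so the C13–O bond and its configuration stay untouched, and the cold, non-nucleophilic conditions spare the C-silyl group.

Step 5
Reactants: 7 (3R)-3-{[tert-butyl(diphenyl)silyl]oxymethyl}-1-(trimethylsilyl)hexa-1,5-diyn-3-ol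
Product: 8 (5R)-5-{[tert-butyl(diphenyl)silyl]oxymethyl}-5-[(trimethylsilyl)ethynyl]oxolan-3-one
Conditions: Ph3PAuNTf2 (5 mol%), 3,5-dichloropyridine N-oxide, MsOH, ClCH2CH2Cl, rt
Reagents that add atoms: 3,5-dichloropyridine N-oxide, [O-][n+]1cc(Cl)cc(Cl)c1
Why: Gold-catalysed oxidation of the terminal alkyne by the N-oxide should generate an α-oxo gold carbene (carbonyl at C11, carbene at C9) that inserts into the tertiary O–H bond and closes the five-membered oxolan-3-one, the silyl-capped alkyne being inert to this oxidation.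

Step 6
Reactants: 8 (5R)-5-{[tert-butyl(diphenyl)silyl]oxymethyl}-5-[(trimethylsilyl)ethynyl]oxolan-3-one; 9 acetaldehyde
Product: 13 (2Z,5R)-5-{[tert-butyl(diphenyl)silyl]oxymethyl}-2-ethylidene-5-[(trimethylsilyl)ethynyl]oxolan-3-one, via lithium enolate 10 (not isolated), via lithium aldolate 11 (not isolated), via mesylate 12 (not isolated)
Conditions: LiN(SiMe3)2, THF, −78 °C; CH3CHO; MsCl, −78 → 0 °C; DBU, rt
Reagents that add atoms: none
Why: Directed aldol condensation in which the amide base should deprotonate the unhindered, oxygen-activated C9 (C12 is neopentylic), the enolate adds to acetaldehyde, and mesylation with E1cB elimination should give the ethylidene ketone as the thermodynamically favoured Z isomer (methyl anti to the carbonyl) without touching C13.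

Step 7
Reactants: 14 β-cyclocitral
Product: 15 1-(2,6,6-trimethylcyclohex-1-en-1-yl)ethan-1-ol (racemic)
Conditions: MeLi, Et2O, −78 → 0 °C
Reagents that add atoms: methyllithium, [Li]C
Why: 1,2-Addition of the organolithium to the enal carbonyl should give the secondary allylic alcohol, whose new stereocentre is destroyed in the next step.

Step 8
Reactants: 15 1-(2,6,6-trimethylcyclohex-1-en-1-yl)ethan-1-ol
Product: 16 1-(2,6,6-trimethylcyclohex-1-en-1-yl)ethan-1-one
Conditions: Dess–Martin periodinane, NaHCO3, CH2Cl2, rt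
Reagents that add atoms: none
Why: Dess–Martin oxidation should convert the hindered secondary allylic alcohol into the methyl ketone under neutral conditions without moving the ring double bond.

Step 9
Reactants: 16 1-(2,6,6-trimethylcyclohex-1-en-1-yl)ethan-1-one
Product: 18 tert-butyl(dimethyl){[1-(2,6,6-trimethylcyclohex-1-en-1-yl)ethenyl]oxy}silane, via lithium enolate 17 (not isolated)
Conditions: LiN(i-Pr)2, THF, −78 °C; TBSOTf, −78 → 0 °C
Reagents that add atoms: tert-butyldimethylsilyl trifluoromethanesulfonate, CC(C)(C)[Si](C)(C)OS(=O)(=O)C(F)(F)F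
Why: Kinetic deprotonation of the acetyl methyl group (the only α-C–H) and O-silylation of the enolate (silyl enol ether formation) should give the cross-conjugated 2-silyloxy diene without deconjugation of the ring alkene.

Step 10
Reactants: 13 (2Z,5R)-5-{[tert-butyl(diphenyl)silyl]oxymethyl}-2-ethylidene-5-[(trimethylsilyl)ethynyl]oxolan-3-one; 18 tert-butyl(dimethyl){[1-(2,6,6-trimethylcyclohex-1-en-1-yl)ethenyl]oxy}silane
Product: 19 (13R)-6-[tert-butyl(dimethyl)silyl]oxy-16-[tert-butyl(diphenyl)silyl]oxy-9α,13-epoxy-15-(trimethylsilyl)-8βH-labd-5-en-14-yn-11-one (spiro adduct, 17-methyl α)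
Conditions: Me2AlCl (1.5 equiv), CH2Cl2, −78 → −20 °C
Reagents that add atoms: none
Why: Proposed new method: Me2AlCl activates the C11 carbonyl of 13, the CH2 terminus C7 of the 2-silyloxy diene adds to the β-carbon C8 and the developing aluminium enolate carbon C9 bonds to C10 of the silyloxyallyl cation, a strongly asynchronous (4+2) cycloaddition with Mukaiyama–Michael character that leaves the silyl enol ether at C5=C6. The closest known reaction type is the Lewis-acid-promoted Diels–Alder reaction of hindered 2-silyloxy dienes and of 1-vinyl-2,6,6-trimethylcyclohexenes with cyclic enones, together with exo-selective cycloadditions of 2-alkylidene cycloalkanones; new are the α-oxygenated exocyclic enone and the creation of two adjacent fully substituted carbons, one of them spiro. Ring B is the only ring closed, as the six-membered ring of an intermolecular (4+2) annulation that is suprafacial on both partners (bonds C7–C8 and C9–C10), which makes the oxolanone spiro at C9. C8 is controlled by the Z geometry of the ethylidene group (methyl cis to the ring oxygen, hence 8α-methyl cis to the 9α-oxygen), C9 and C10 by the exo arrangement in which the aluminium-bound carbonyl points away from ring A and its C4 gem-dimethyl group so that C11 ends up syn to the C10 methyl, and the sense of all three relative to C13 by attack on the enone face that carries the slim alkynyl group, anti to the tert-butyldiphenylsilyloxymethyl arm. The step needs regioselectivity, secured by the polarity match of nucleophilic C7 with electrophilic C8 and of the captodative C9 with the tertiary cationic C10, exo selectivity, secured by the fixed s-cis exocyclic enone, and π-facial selectivity, secured only by the size difference of the two C13 substituents, which is why the larger silyl ether was installed.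

Step 11
Reactants: 19 spiro adduct (C11 ketone, C5=C6 silyl enol ether)
Product: 20 (13R)-6-[tert-butyl(dimethyl)silyl]oxy-16-[tert-butyl(diphenyl)silyl]oxy-9α,13-epoxy-15-(trimethylsilyl)-8βH-labd-5-en-14-yn-11-ol (C11 epimers)
Conditions: NaBH4, EtOH–THF, 0 °C → rt
Reagents that add atoms: none
Why: Borohydride reduction should affect only the C11 ketone because C6 is masked as its silyl enol ether, and the configuration of the new carbinol carbon is irrelevant since this oxygen is removed in step 13.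

Step 12
Reactants: 20 C11 alcohol
Product: 23 O-[(13R)-6-[tert-butyl(dimethyl)silyl]oxy-16-[tert-butyl(diphenyl)silyl]oxy-9α,13-epoxy-15-(trimethylsilyl)-8βH-labd-5-en-14-yn-11-yl] S-methyl carbonodithioate, via sodium alkoxide 21 (not isolated), via sodium xanthate 22 (not isolated)
Conditions: NaH, imidazole (cat.), THF, 0 °C; CS2; MeI, rt
Reagents that add atoms: carbon disulfide, S=C=S; iodomethane, CI
Why: Xanthate formation (first half of the Barton–McCombie deoxygenation) should work on the hindered secondary alkoxide because CS2 and MeI are small electrophiles, and the base does not touch the silyl groups.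

Step 13
Reactants: 23 C11 xanthate
Product: 24 (13R)-6-[tert-butyl(dimethyl)silyl]oxy-16-[tert-butyl(diphenyl)silyl]oxy-9α,13-epoxy-15-(trimethylsilyl)-8βH-labd-5-en-14-yne
Conditions: n-Bu3SnH, AIBN (cat.), toluene, 100 °C
Reagents that add atoms: none
Why: Barton–McCombie radical deoxygenation, in which the stannyl radical adds to the thiocarbonyl, the C11–O bond fragments and the secondary radical should abstract hydrogen from the stannane faster than it could add to the silyl-capped alkyne, the neutral conditions preserving the silyl enol ether.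

Step 14
Reactants: 24 C11-deoxygenated silyl enol ether
Product: 25 (13R)-16-[tert-butyl(diphenyl)silyl]oxy-9α,13-epoxy-15-(trimethylsilyl)-5αH,8βH-labd-14-yn-6-one
Conditions: 1 M HCl, THF, rt
Reagents that add atoms: none
Why: Acid hydrolysis of the silyl enol ether (protodesilylation) should give the C6 ketone with C5 protonated and equilibrated through the enol to the trans ring fusion (5α-H), while the primary tert-butyldiphenylsilyl ether and the C-silyl alkyne withstand dilute acid.

Step 15
Reactants: 25 trans-fused 6-ketone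
Product: 27 (13R)-16-[tert-butyl(diphenyl)silyl]oxy-9α,13-epoxy-6-(triethylsilyloxy)-15-(trimethylsilyl)-5αH,8βH-labd-6-en-14-yne, via lithium enolate 26 (not isolated)
Conditions: LiN(i-Pr)2, THF, −78 °C; Et3SiCl, Et3N, −78 → 0 °C
Reagents that add atoms: chlorotriethylsilane, CC[Si](Cl)(CC)CC
Why: Kinetic enolisation with the amide base should occur at the C7 methylene (C5–H is tertiary and lies between two quaternary carbons), and O-silylation (silyl enol ether formation) fixes the C6=C7 enol ether.

Step 16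
Reactants: 27 C6=C7 triethylsilyl enol ether
Product: 29 (13R)-16-[tert-butyl(diphenyl)silyl]oxy-9α,13-epoxy-7α-(triethylsilyloxy)-15-(trimethylsilyl)-5αH,8βH-labd-14-yn-6-one, via silyloxy epoxide 28 (not isolated)
Conditions: mCPBA, NaHCO3, CH2Cl2, −20 → 0 °C
Reagents that add atoms: 3-chloroperoxybenzoic acid, OOC(=O)c1cccc(Cl)c1
Why: Rubottom oxidation, in which the peracid should epoxidise the enol ether from the α face (the β face is blocked by the C10 and 4β methyl groups) and the silyloxy epoxide opens with 1,4-silyl shift to the 7α-silyloxy 6-ketone.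

Step 17
Reactants: 29 7α-silyloxy 6-ketone
Product: 30 (13R)-16-[tert-butyl(diphenyl)silyl]oxy-9α,13-epoxy-7α-(triethylsilyloxy)-15-(trimethylsilyl)-5αH,8βH-labd-14-yn-6β-ol
Conditions: LiAlH4, THF, −20 → 0 °C
Reagents that add atoms: none
Why: Hydride reduction of the C6 ketone should take place from the α face, because axial β attack is blocked by the syn-axial C10 and 4β methyl groups, and so give the axial 6β-alcohol.

Step 18
Reactants: 30 6β-alcohol
Product: 31 (13R)-16-[tert-butyl(diphenyl)silyl]oxy-9α,13-epoxy-7α-(triethylsilyloxy)-15-(trimethylsilyl)-5αH,8βH-labd-14-yn-6β-yl acetate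
Conditions: Ac2O, DMAP, Et3N, CH2Cl2, 40 °C
Reagents that add atoms: acetic anhydride, CC(=O)OC(C)=O
Why: DMAP-catalysed acylation (Steglich-type acyl transfer) should acetylate the only free hydroxyl, and the trans-diaxial 7α-silyl ether can neither migrate nor be acetylated, so that O6 and O7 stay differentiated.

Step 19
Reactants: 31 6β-acetate
Product: 32 (13R)-6β-acetoxy-9α,13-epoxy-5αH,8βH-labd-14-yne-7α,16-diol
Conditions: Bu4NF, THF, 0 °C → rt
Reagents that add atoms: none
Why: Fluoride-mediated desilylation should remove the O-triethylsilyl, O-tert-butyldiphenylsilyl and C-trimethylsilyl groups in one operation, while the hindered axial acetate survives and cannot migrate to the trans-diaxial 7α-hydroxyl.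

Step 20
Reactants: 32 alkynyl diol
Product: 33 6β-acetoxy-9α,13R:15,16-diepoxy-5αH,8βH-labd-14-en-7α-ol
Conditions: Mo(CO)6 (30 mol%), Et3N, Et2O, hν (350 nm), rt
Reagents that add atoms: none
Why: Metal-vinylidene cycloisomerisation of the 3-butyn-1-ol unit promoted by (Et3N)Mo(CO)5 (alkynol cycloisomerisation, 5-endo overall) should close the 2,3-dihydrofuran on the quaternary C13 without touching its configuration, the 7α-hydroxyl being too remote to compete.

Step 21
Reactants: 33 dihydrofuran 7α-alcohol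
Product: 34 6β-acetoxy-9α,13R:15,16-diepoxy-5αH,8βH-labd-14-en-7-one (CNP0224709.1)
Conditions: Dess–Martin periodinane, NaHCO3, CH2Cl2, 0 °C → rt
Reagents that add atoms: none
Why: Dess–Martin oxidation of the secondary 7α-alcohol under buffered, non-basic conditions should give the 7-ketone last, so that the enol ether, the acetoxy-bearing C6, the equatorial 8α-methyl group and the base-labile β-alkoxy ketone (C7 with the C9–O bond) are not put at risk.

Compound list
1 | 2-bromoprop-2-en-1-ol | C=C(Br)CO | starting material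
2 | ethynyltrimethylsilane | C#C[Si](C)(C)C | starting material
3 | 2-methylidene-4-(trimethylsilyl)but-3-yn-1-ol | C=C(CO)C#C[Si](C)(C)C | intermediate
4 | [(2R)-2-[(trimethylsilyl)ethynyl]oxiran-2-yl]methanol | OC[C@@]1(CO1)C#C[Si](C)(C)C | intermediate
5 | tert-butyl{[(2S)-2-[(trimethylsilyl)ethynyl]oxiran-2-yl]methoxy}diphenylsilane | CC(C)(C)[Si](OC[C@@]1(CO1)C#C[Si](C)(C)C)(c1ccccc1)c1ccccc1 | intermediate
6 | acetylene | C#C | starting material
7 | (3R)-3-{[tert-butyl(diphenyl)silyl]oxymethyl}-1-(trimethylsilyl)hexa-1,5-diyn-3-ol | C#CC[C@@](O)(C#C[Si](C)(C)C)CO[Si](c1ccccc1)(c1ccccc1)C(C)(C)C | intermediate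
8 | (5R)-5-{[tert-butyl(diphenyl)silyl]oxymethyl}-5-[(trimethylsilyl)ethynyl]oxolan-3-one | O=C1C[C@@](OC1)(C#C[Si](C)(C)C)CO[Si](c1ccccc1)(c1ccccc1)C(C)(C)C | intermediate
9 | acetaldehyde | CC=O | starting material
10 | lithium enolate of 8 (C9=C11 enolate) | C1=C([O-])C[C@@](O1)(C#C[Si](C)(C)C)CO[Si](c2ccccc2)(c2ccccc2)C(C)(C)C.[Li+] | intermediate
11 | lithium aldolate, (5R)-2-(1-oxidoethyl) derivative of 8 (C8/C9 epimers) | CC([O-])C1C(=O)C[C@@](O1)(C#C[Si](C)(C)C)CO[Si](c2ccccc2)(c2ccccc2)C(C)(C)C.[Li+] | intermediate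
12 | mesylate, (5R)-2-[1-(methanesulfonyloxy)ethyl] derivative of 8 (C8/C9 epimers) | CC(OS(C)(=O)=O)C1C(=O)C[C@@](O1)(C#C[Si](C)(C)C)CO[Si](c2ccccc2)(c2ccccc2)C(C)(C)C | intermediate
13 | (2Z,5R)-5-{[tert-butyl(diphenyl)silyl]oxymethyl}-2-ethylidene-5-[(trimethylsilyl)ethynyl]oxolan-3-one | C/C=C1/C(=O)C[C@@](O1)(C#C[Si](C)(C)C)CO[Si](c2ccccc2)(c2ccccc2)C(C)(C)C | intermediate
14 | β-cyclocitral (2,6,6-trimethylcyclohex-1-ene-1-carbaldehyde) | CC1=C(C=O)C(C)(C)CCC1 | starting material
15 | 1-(2,6,6-trimethylcyclohex-1-en-1-yl)ethan-1-ol (racemic) | CC(O)C1=C(C)CCCC1(C)C | intermediate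
16 | 1-(2,6,6-trimethylcyclohex-1-en-1-yl)ethan-1-one | CC(=O)C1=C(C)CCCC1(C)C | intermediate
17 | lithium enolate of 16 | [Li+].[O-]C(=C)C1=C(C)CCCC1(C)C | intermediate
18 | tert-butyl(dimethyl){[1-(2,6,6-trimethylcyclohex-1-en-1-yl)ethenyl]oxy}silane | C=C(O[Si](C)(C)C(C)(C)C)C1=C(C)CCCC1(C)C | intermediate
19 | (13R)-6-[tert-butyl(dimethyl)silyl]oxy-16-[tert-butyl(diphenyl)silyl]oxy-9α,13-epoxy-15-(trimethylsilyl)-8βH-labd-5-en-14-yn-11-one | C=1(O[Si](C)(C)C(C)(C)C)C[C@@H](C)[C@]2(C(=O)C[C@@](O2)(C#C[Si](C)(C)C)CO[Si](c3ccccc3)(c3ccccc3)C(C)(C)C)[C@@]2(C)CCCC(C)(C)C=12 | intermediate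
20 | 11-hydroxy analogue of 19 (C11 epimers) | C=1(O[Si](C)(C)C(C)(C)C)C[C@@H](C)[C@]2(C(O)C[C@@](O2)(C#C[Si](C)(C)C)CO[Si](c3ccccc3)(c3ccccc3)C(C)(C)C)[C@@]2(C)CCCC(C)(C)C=12 | intermediate
21 | sodium alkoxide of 20 | C=1(O[Si](C)(C)C(C)(C)C)C[C@@H](C)[C@]2(C([O-])C[C@@](O2)(C#C[Si](C)(C)C)CO[Si](c3ccccc3)(c3ccccc3)C(C)(C)C)[C@@]2(C)CCCC(C)(C)C=12.[Na+] | intermediate
22 | sodium O-(11-yl) carbonodithioate of 20 | C=1(O[Si](C)(C)C(C)(C)C)C[C@@H](C)[C@]2(C(OC(=S)[S-])C[C@@](O2)(C#C[Si](C)(C)C)CO[Si](c3ccccc3)(c3ccccc3)C(C)(C)C)[C@@]2(C)CCCC(C)(C)C=12.[Na+] | intermediate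
23 | O-(11-yl) S-methyl carbonodithioate of 20 | C=1(O[Si](C)(C)C(C)(C)C)C[C@@H](C)[C@]2(C(OC(=S)SC)C[C@@](O2)(C#C[Si](C)(C)C)CO[Si](c3ccccc3)(c3ccccc3)C(C)(C)C)[C@@]2(C)CCCC(C)(C)C=12 | intermediate
24 | (13R)-6-[tert-butyl(dimethyl)silyl]oxy-16-[tert-butyl(diphenyl)silyl]oxy-9α,13-epoxy-15-(trimethylsilyl)-8βH-labd-5-en-14-yne | C=1(O[Si](C)(C)C(C)(C)C)C[C@@H](C)[C@]2(CC[C@@](O2)(C#C[Si](C)(C)C)CO[Si](c3ccccc3)(c3ccccc3)C(C)(C)C)[C@@]2(C)CCCC(C)(C)C=12 | intermediate
25 | (13R)-16-[tert-butyl(diphenyl)silyl]oxy-9α,13-epoxy-15-(trimethylsilyl)-5αH,8βH-labd-14-yn-6-one | O=C1C[C@@H](C)[C@]2(CC[C@@](O2)(C#C[Si](C)(C)C)CO[Si](c3ccccc3)(c3ccccc3)C(C)(C)C)[C@@]2(C)CCCC(C)(C)[C@H]12 | intermediate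
26 | lithium C6=C7 enolate of 25 | [Li+].[O-]C1=C[C@@H](C)[C@]2(CC[C@@](O2)(C#C[Si](C)(C)C)CO[Si](c3ccccc3)(c3ccccc3)C(C)(C)C)[C@@]2(C)CCCC(C)(C)[C@H]12 | intermediate
27 | (13R)-16-[tert-butyl(diphenyl)silyl]oxy-9α,13-epoxy-6-(triethylsilyloxy)-15-(trimethylsilyl)-5αH,8βH-labd-6-en-14-yne | CC[Si](CC)(CC)OC1=C[C@@H](C)[C@]2(CC[C@@](O2)(C#C[Si](C)(C)C)CO[Si](c3ccccc3)(c3ccccc3)C(C)(C)C)[C@@]2(C)CCCC(C)(C)[C@H]12 | intermediate
28 | 6α,7α-epoxide of 27 (6β-triethylsilyloxy) | CC[Si](CC)(CC)O[C@@]14O[C@H]4[C@@H](C)[C@]2(CC[C@@](O2)(C#C[Si](C)(C)C)CO[Si](c3ccccc3)(c3ccccc3)C(C)(C)C)[C@@]2(C)CCCC(C)(C)[C@H]12 | intermediate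
29 | (13R)-16-[tert-butyl(diphenyl)silyl]oxy-9α,13-epoxy-7α-(triethylsilyloxy)-15-(trimethylsilyl)-5αH,8βH-labd-14-yn-6-one | O=C1[C@@H](O[Si](CC)(CC)CC)[C@@H](C)[C@]2(CC[C@@](O2)(C#C[Si](C)(C)C)CO[Si](c3ccccc3)(c3ccccc3)C(C)(C)C)[C@@]2(C)CCCC(C)(C)[C@H]12 | intermediate
30 | (13R)-16-[tert-butyl(diphenyl)silyl]oxy-9α,13-epoxy-7α-(triethylsilyloxy)-15-(trimethylsilyl)-5αH,8βH-labd-14-yn-6β-ol | O[C@@H]1[C@@H](O[Si](CC)(CC)CC)[C@@H](C)[C@]2(CC[C@@](O2)(C#C[Si](C)(C)C)CO[Si](c3ccccc3)(c3ccccc3)C(C)(C)C)[C@@]2(C)CCCC(C)(C)[C@H]12 | intermediate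
31 | 6β-acetate of 30 | CC(=O)O[C@@H]1[C@@H](O[Si](CC)(CC)CC)[C@@H](C)[C@]2(CC[C@@](O2)(C#C[Si](C)(C)C)CO[Si](c3ccccc3)(c3ccccc3)C(C)(C)C)[C@@]2(C)CCCC(C)(C)[C@H]12 | intermediate
32 | (13R)-6β-acetoxy-9α,13-epoxy-5αH,8βH-labd-14-yne-7α,16-diol | CC(=O)O[C@@H]1[C@@H](O)[C@@H](C)[C@]2(CC[C@@](O2)(C#C)CO)[C@@]2(C)CCCC(C)(C)[C@H]12 | intermediate
33 | 6β-acetoxy-9α,13R:15,16-diepoxy-5αH,8βH-labd-14-en-7α-ol | CC(=O)O[C@@H]1[C@@H](O)[C@@H](C)[C@]2(CC[C@]3(C=COC3)O2)[C@@]2(C)CCCC(C)(C)[C@H]12 | intermediate
34 | 6β-acetoxy-9α,13R:15,16-diepoxy-5αH,8βH-labd-14-en-7-one (CNP0224709.1) | CC(=O)O[C@@H]1C(=O)[C@@H](C)[C@]2(CC[C@]3(C=COC3)O2)[C@@]2(C)CCCC(C)(C)[C@H]12 | target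

Total step count: 21. Longest linear sequence: 18 steps (steps 1–6, 10, 11–21).

Steps most likely to fail

Step 10 (proposed new method). The annulation may stop after the first C–C bond (C7–C8) and deliver open-chain Michael products, or it may close through the enolate oxygen instead of C9. It may also show poor exo or π-facial selectivity at the two adjacent fully substituted carbons, and adventitious acid may protodesilylate the diene. The fallback uses known reactions only, sets out from 13 and 18 and comes back at 25. A TBSOTf-catalysed Mukaiyama–Michael addition with acidic work-up should give the open-chain enone ketone F1. KN(SiMe3)2 in THF should then close ring B by intramolecular Michael addition of the C9 enolate to C10 of the tetrasubstituted enone, giving the tricyclic 6,11-diketone F2, whose C8 epimers are separated at this point. NaBH4 at low temperature should reduce the more electrophilic oxolanone carbonyl C11 to the keto alcohol F3. This is converted into the xanthate F4 (NaH, CS2, MeI) and deoxygenated with n-Bu3SnH/AIBN to ketone 25.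

Step 6. Enolisation may occur at C12 instead of C9 or on both sides, acetaldehyde may self-condense, and the aldolate may revert before it is trapped. The fallback sets out from 8 and comes back at 13. TBSOTf/Et3N should give the thermodynamic silyl enol ether F5, with the double bond toward the oxygen-bearing C9. A BF3·OEt2-mediated Mukaiyama aldol addition to acetaldehyde should give the β-hydroxy ketone F6. Mesylation and elimination (MsCl, Et3N; DBU), passing through mesylate 12, should then give 13.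

Step 18. Acyl transfer to the axial 6β-hydroxyl, which is 1,3-diaxial to two methyl groups, may be too slow, and forcing conditions may cost the triethylsilyl ether. The fallback sets out from 30 and comes back at 31. Deprotonation with KN(SiMe3)2 (THF, −78 °C) should give the potassium alkoxide F7, which is acylated directly with acetyl chloride; the trans-diaxial silyl ether cannot migrate to the alkoxide.

Further compounds
F1 | step 10 | (5R)-5-{[tert-butyl(diphenyl)silyl]oxymethyl}-2-[4-oxo-4-(2,6,6-trimethylcyclohex-1-en-1-yl)butan-2-yl]-5-[(trimethylsilyl)ethynyl]oxolan-3-one (C8/C9 epimers) | CC1=C(C(=O)CC(C)C2C(=O)C[C@@](O2)(C#C[Si](C)(C)C)CO[Si](c3ccccc3)(c3ccccc3)C(C)(C)C)C(C)(C)CCC1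
F2 | step 10 | (13R)-16-[tert-butyl(diphenyl)silyl]oxy-9α,13-epoxy-15-(trimethylsilyl)-5αH,8βH-labd-14-yne-6,11-dione | O=C1C[C@@H](C)[C@]2(C(=O)C[C@@](O2)(C#C[Si](C)(C)C)CO[Si](c3ccccc3)(c3ccccc3)C(C)(C)C)[C@@]2(C)CCCC(C)(C)[C@H]12
F3 | step 10 | (13R)-16-[tert-butyl(diphenyl)silyl]oxy-9α,13-epoxy-11-hydroxy-15-(trimethylsilyl)-5αH,8βH-labd-14-yn-6-one (C11 epimers) | O=C1C[C@@H](C)[C@]2(C(O)C[C@@](O2)(C#C[Si](C)(C)C)CO[Si](c3ccccc3)(c3ccccc3)C(C)(C)C)[C@@]2(C)CCCC(C)(C)[C@H]12
F4 | step 10 | O-(11-yl) S-methyl carbonodithioate of F3 | O=C1C[C@@H](C)[C@]2(C(OC(=S)SC)C[C@@](O2)(C#C[Si](C)(C)C)CO[Si](c3ccccc3)(c3ccccc3)C(C)(C)C)[C@@]2(C)CCCC(C)(C)[C@H]12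
F5 | step 6 | (5R)-3-[tert-butyl(dimethyl)silyl]oxy-5-{[tert-butyl(diphenyl)silyl]oxymethyl}-5-[(trimethylsilyl)ethynyl]-4,5-dihydrofuran | C1=C(O[Si](C)(C)C(C)(C)C)C[C@@](O1)(C#C[Si](C)(C)C)CO[Si](c2ccccc2)(c2ccccc2)C(C)(C)C
F6 | step 6 | (5R)-5-{[tert-butyl(diphenyl)silyl]oxymethyl}-2-(1-hydroxyethyl)-5-[(trimethylsilyl)ethynyl]oxolan-3-one (C8/C9 epimers) | CC(O)C1C(=O)C[C@@](O1)(C#C[Si](C)(C)C)CO[Si](c2ccccc2)(c2ccccc2)C(C)(C)C
F7 | step 18 | potassium 6β-alkoxide of 30 | [K+].[O-][C@@H]1[C@@H](O[Si](CC)(CC)CC)[C@@H](C)[C@]2(CC[C@@](O2)(C#C[Si](C)(C)C)CO[Si](c3ccccc3)(c3ccccc3)C(C)(C)C)[C@@]2(C)CCCC(C)(C)[C@H]12
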